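**Retrosynthetic overview**

1. Cardopatine 20 is the C2-symmetric trans-(1R,2R)-cyclobutane with a (2,2'-bithiophen-5-yl)ethynyl group on each stereocentre (ring numbering: C1 and C2 are the stereocentres, C3 and C4 the methylenes, C4 next to C1). Both C(sp)–thienyl bonds are cut last (double Sonogashira of diyne 19 with bromide 18); 19 comes from the mono-silylated diyne 17.
2. The ethynyl group on C2 is traced back to a C2–B bond (Zweifel-type alkynylation with retention), which leads to the trans-cyclobutylboronate 11.
3. The strategy rests on the ring bond C1–C4, between an alkyne-bearing stereocentre and a ring CH2. It can be made from a propargylic C1–copper bond and a primary sulfonate while C2 takes up boron in the same event, so 11 opens to the acyclic Z-enyne mesylate 8 and B2pin2 9.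
4. Mesylate 8 is built in four steps from but-3-yn-1-ol 1 and ethynyltriisopropylsilane 5 through the Z-vinyl iodide 4.
5. Ring order: the cyclobutane is the only ring formed; it is closed in step 5, where both stereocentres are set.

Key step: step 5

Assumption: the sense of induction of the bisphosphine with an alkynyl-substituted Z-alkene cannot be assigned in advance, so step 5 is written with (S)-Segphos and the (R)-ligand is taken instead if the first run shows the (1S,2S) boronate.

**Route**

Step 1
Reactants: 1 but-3-yn-1-ol; 2 N-iodosuccinimide
Product: 3 4-iodobut-3-yn-1-ol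
Conditions: NIS (1.1 equiv), AgNO3 (10 mol %), acetone, rt, dark
Reagents that add atoms: N-iodosuccinimide (2), O=C1CCC(=O)N1I
Why: Silver-catalysed electrophilic iodination of the terminal alkyne C–H by N-iodosuccinimide is selective for the sp C–H and should leave the primary alcohol untouched.

Step 2
Reactants: 3 4-iodobut-3-yn-1-ol
Product: 4 (Z)-4-iodobut-3-en-1-ol
Conditions: 2-nitrobenzenesulfonyl hydrazide (2 equiv), Et3N, THF/i-PrOH, rt
Reagents that add atoms: none
Why: Diimide reduction: the diimide released from the sulfonyl hydrazide delivers two hydrogens to the same face of the iodoalkyne in a concerted transfer, so the Z-vinyl iodide should form with the C–I bond intact, provided the reaction is stopped before the slower reduction of the alkene sets in.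

Step 3
Reactants: 4 (Z)-4-iodobut-3-en-1-ol; 5 ethynyltriisopropylsilane
Product: 6 (Z)-6-(triisopropylsilyl)hex-3-en-5-yn-1-ol
Conditions: Pd(PPh3)2Cl2 (2 mol %), CuI (4 mol %), i-Pr2NH, THF, rt
Reagents that add atoms: ethynyltriisopropylsilane (5), C#C[Si](C(C)C)(C(C)C)C(C)C
Why: Sonogashira coupling of a vinyl iodide runs at room temperature with retention of the alkene geometry, and neither the free alcohol nor the silyl group should interfere.

Step 4
Reactants: 6 (Z)-6-(triisopropylsilyl)hex-3-en-5-yn-1-ol; 7 methanesulfonyl chloride
Product: 8 (Z)-6-(triisopropylsilyl)hex-3-en-5-yn-1-yl methanesulfonate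
Conditions: MsCl, Et3N, CH2Cl2, 0 °C
Reagents that add atoms: methanesulfonyl chloride (7), CS(=O)(=O)Cl
Why: Sulfonylation of the primary alcohol is fast at 0 °C and turns the future C4 into the electrophile for ring closure without touching the Z-enyne.

Step 5
Reactants: 8 (Z)-6-(triisopropylsilyl)hex-3-en-5-yn-1-yl methanesulfonate; 9 bis(pinacolato)diboron
Product: 11 (1R,2R)-2-[(triisopropylsilyl)ethynyl]cyclobutylboronic acid pinacol ester, via propargylic copper adduct 10 (not isolated)
Conditions: CuCl (5 mol %), (S)-Segphos (5 mol %), B2pin2 (1.2 equiv), KO-t-Bu (1.2 equiv), THF, rt, 8 added last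
Reagents that add atoms: bis(pinacolato)diboron (9), CC1(C)OB(OC1(C)C)B1OC(C)(C)C(C)(C)O1
Why: Proposed new method: CuCl, the bisphosphine and KO-t-Bu should give a ligated copper alkoxide that is borylated by B2pin2, and the resulting copper boryl should add syn across the Z-alkene of 8 with boron on the carbon remote from the alkyne (future C2) and copper on the propargylic carbon (future C1), after which the C1–Cu bond of 10 attacks the primary mesylate carbon (future C4) by oxidative addition to a five-membered cupracycle of trivalent copper and reductive elimination, the copper alkoxide being returned by KO-t-Bu. The closest known reaction type is the copper-catalysed enantioselective borylative exo-cyclisation of (Z)-homoallylic sulfonates that carry a silyl or an aryl group on the alkene and give trans-2-substituted cyclobutylboronates; an alkynyl group in that position, and thus a propargylic copper nucleophile, has not been shown. The cyclobutane is closed in the 4-exo-tet mode through the new C1–C4 bond. C2 is set by the chiral bisphosphine in the enantio-determining borylcupration and cannot epimerise afterwards, while C1 follows from the Z geometry of the alkene through syn addition and substitution with retention at the copper-bearing carbon, which places the alkynyl group trans to boron. If the propargylic copper equilibrates with its allenyl form, both forms should still converge on the same ring, because closure at the allenyl terminus would need a six-membered cyclic allene, and the trans isomer is also the less strained one. The step needs the copper boryl to choose the alkene over the alkyne and ring closure to outrun base-induced loss of methanesulfonic acid: the bulky triisopropylsilyl group shields the triple bond, and the tert-butoxide is largely bound as the diboron ate complex and the copper alkoxide, not free in solution.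

Step 6
Reactants: 11 (1R,2R)-2-[(triisopropylsilyl)ethynyl]cyclobutylboronic acid pinacol ester; 12 vinyl bromide
Product: 15 (1R,2R)-1-(1-bromoethenyl)-2-[(triisopropylsilyl)ethynyl]cyclobutane, via lithium boronate complex 13 (not isolated), via iodo bromo boronic ester 14 (not isolated)
Conditions: vinyl bromide (3 equiv), LiN(i-Pr)2 (3 equiv, slow addition), THF, −78 °C; then I2, MeOH, −78 °C; then NaOMe, MeOH, −78 °C to rt
Reagents that add atoms: vinyl bromide (12), C=CBr
Why: Zweifel-type olefination: 1-bromoethenyllithium, generated in the presence of 11, adds to boron, iodine then triggers a stereospecific 1,2-shift of the cyclobutyl group to the bromine-bearing carbon with retention at the migrating ring carbon, and methoxide-induced anti elimination of boron and iodide releases the 2-bromoalkene, so the trans (1R,2R) arrangement should be carried over.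

Step 7
Reactants: 15 (1R,2R)-1-(1-bromoethenyl)-2-[(triisopropylsilyl)ethynyl]cyclobutane
Product: 17 (1R,2R)-1-ethynyl-2-[(triisopropylsilyl)ethynyl]cyclobutane, via lithium acetylide 16 (not isolated)
Conditions: LiN(i-Pr)2 (2.5 equiv), THF, −78 °C to 0 °C; then H2O
Reagents that add atoms: none
Why: Base-induced dehydrobromination (anti elimination across the 1-bromoethenyl group) gives the terminal alkyne, held as its lithium acetylide until the aqueous quench, and the ring C–H bonds should not be deprotonated under these conditions.

Step 8
Reactants: 17 (1R,2R)-1-ethynyl-2-[(triisopropylsilyl)ethynyl]cyclobutane; 18 5-bromo-2,2'-bithiophene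
Product: 20 cardopatine, (1R,2R)-1,2-bis[(2,2'-bithiophen-5-yl)ethynyl]cyclobutane, via trans-diethynylcyclobutane 19 (not isolated)
Conditions: Bu4NF (1.2 equiv), THF, 0 °C to rt; then 18 (2.4 equiv), Pd(PPh3)4 (5 mol %), CuI (10 mol %), i-Pr2NH, 55 °C, degassed, closed vessel, dark
Reagents that add atoms: 5-bromo-2,2'-bithiophene (18), Brc1ccc(-c2cccs2)s1
Why: Fluoride cleaves the C(sp)–Si bond, and the volatile diyne is not isolated but coupled at both termini in the same flask by Sonogashira coupling with the bromobithiophene, a reaction that does not touch the two ring stereocentres.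

**Compound list**

1 | but-3-yn-1-ol | C#CCCO | starting material
2 | N-iodosuccinimide | O=C1CCC(=O)N1I | starting material
3 | 4-iodobut-3-yn-1-ol | OCCC#CI | intermediate
4 | (Z)-4-iodobut-3-en-1-ol | OCC/C=C\I | intermediate
5 | ethynyltriisopropylsilane | C#C[Si](C(C)C)(C(C)C)C(C)C | starting material
6 | (Z)-6-(triisopropylsilyl)hex-3-en-5-yn-1-ol | OCC/C=C\C#C[Si](C(C)C)(C(C)C)C(C)C | intermediate
7 | methanesulfonyl chloride | CS(=O)(=O)Cl | starting material
8 | (Z)-6-(triisopropylsilyl)hex-3-en-5-yn-1-yl methanesulfonate | CS(=O)(=O)OCC/C=C\C#C[Si](C(C)C)(C(C)C)C(C)C | intermediate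
9 | bis(pinacolato)diboron | CC1(C)OB(OC1(C)C)B1OC(C)(C)C(C)(C)O1 | starting material
10 | [(3R,4R)-1-(methanesulfonyloxy)-3-(4,4,5,5-tetramethyl-1,3,2-dioxaborolan-2-yl)-6-(triisopropylsilyl)hex-5-yn-4-yl]copper (bisphosphine ligand not drawn; may equilibrate with its allenyl form) | CC(C)[Si](C(C)C)(C(C)C)C#C[C@H]([Cu])[C@@H](CCOS(C)(=O)=O)B1OC(C)(C)C(C)(C)O1 | intermediate (not isolated)
11 | (1R,2R)-2-[(triisopropylsilyl)ethynyl]cyclobutylboronic acid pinacol ester | CC(C)[Si](C(C)C)(C(C)C)C#C[C@@H]1CC[C@H]1B1OC(C)(C)C(C)(C)O1 | intermediate
12 | vinyl bromide | C=CBr | starting material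
13 | lithium (1-bromoethenyl)(pinacolato)[(1R,2R)-2-[(triisopropylsilyl)ethynyl]cyclobutyl]borate | [Li+].CC(C)[Si](C(C)C)(C(C)C)C#C[C@@H]1CC[C@H]1[B-]1(C(Br)=C)OC(C)(C)C(C)(C)O1 | intermediate (not isolated)
14 | 2-{1-bromo-2-iodo-1-[(1R,2R)-2-[(triisopropylsilyl)ethynyl]cyclobutyl]ethyl}-4,4,5,5-tetramethyl-1,3,2-dioxaborolane (either configuration at the bromine-bearing carbon) | CC(C)[Si](C(C)C)(C(C)C)C#C[C@@H]1CC[C@H]1C(Br)(CI)B1OC(C)(C)C(C)(C)O1 | intermediate (not isolated)
15 | (1R,2R)-1-(1-bromoethenyl)-2-[(triisopropylsilyl)ethynyl]cyclobutane | CC(C)[Si](C(C)C)(C(C)C)C#C[C@@H]1CC[C@H]1C(Br)=C | intermediate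
16 | {[(1R,2R)-2-[(triisopropylsilyl)ethynyl]cyclobutyl]ethynyl}lithium | CC(C)[Si](C(C)C)(C(C)C)C#C[C@@H]1CC[C@H]1C#C[Li] | intermediate (not isolated)
17 | (1R,2R)-1-ethynyl-2-[(triisopropylsilyl)ethynyl]cyclobutane | CC(C)[Si](C(C)C)(C(C)C)C#C[C@@H]1CC[C@H]1C#C | intermediate
18 | 5-bromo-2,2'-bithiophene | Brc1ccc(-c2cccs2)s1 | starting material
19 | (1R,2R)-1,2-diethynylcyclobutane | C#C[C@@H]1CC[C@H]1C#C | intermediate (not isolated)
20 | cardopatine, (1R,2R)-1,2-bis[(2,2'-bithiophen-5-yl)ethynyl]cyclobutane | C(#C[C@@H]1CC[C@H]1C#Cc1ccc(-c2cccs2)s1)c1ccc(-c2cccs2)s1 | target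

**Step count**

Total: 8 steps. Longest linear sequence: 8 steps (from but-3-yn-1-ol 1).

**Steps most likely to fail**

1. Step 5 (the proposed new method). What may go wrong:
- borylcupration at the triple bond, or with reversed regiochemistry, which would lead to three-membered ring closure;
- base-induced elimination of the mesylate before the copper boryl adds;
- protonation of the propargylic or allenyl copper instead of ring closure;
- weak facial discrimination, because the slim alkynyl group differentiates the alkene faces less than a silyl or aryl group does.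

Fallback, by known chemistry: the borylative ring closure is given up and the four-membered ring is taken from a commercial meso compound. None of compounds 1–17 is used; the fallback sets out from commercial cis-cyclobutane-1,2-dicarboxylic anhydride F1 and comes back to the route at diyne 19. Alkaloid-mediated desymmetrising methanolysis of F1 (quinine or quinidine, MeOH, toluene, −55 °C, the pseudo-enantiomer being chosen that gives the 1R,2S acid ester) should give (1R,2S)-2-(methoxycarbonyl)cyclobutane-1-carboxylic acid F2. NaOMe in MeOH should epimerise only the ester-bearing carbon to the more stable trans acid ester (1R,2R)-2-(methoxycarbonyl)cyclobutane-1-carboxylic acid F3. LiAlH4 in THF should reduce both carbonyl groups to the C2-symmetric diol [(1R,2R)-cyclobutane-1,2-diyl]dimethanol F4. Swern oxidation should give (1R,2R)-cyclobutane-1,2-dicarbaldehyde F5, which is used at once, because epimerisation through the meso cis dialdehyde would erode the enantiomeric purity. Corey–Fuchs dibromo-olefination (CBr4, PPh3, CH2Cl2, 0 °C) should give (1R,2R)-1,2-bis(2,2-dibromoethenyl)cyclobutane F6. n-BuLi (THF, −78 °C) followed by protonation should deliver 19 as a THF solution, which enters the coupling stage of step 8 with 18.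

2. Step 6. What may go wrong: decomposition of the 1-bromoethenyllithium carbenoid before it is captured by the hindered secondary boronic ester, incomplete formation of the boronate complex, or competing Matteson-type displacement of bromide in 14 by methoxide instead of elimination.

Fallback: it sets out from boronate 11 and comes back at alkyne 17, building the alkyne one carbon at a time. Matteson homologation with LiCHCl2 (CH2Cl2, n-BuLi, THF, −100 °C, then warming) should insert a CHCl unit into the C–B bond with retention at the ring carbon and give 2-{chloro[(1R,2R)-2-[(triisopropylsilyl)ethynyl]cyclobutyl]methyl}-4,4,5,5-tetramethyl-1,3,2-dioxaborolane F7. Oxidation with buffered H2O2 (or NaBO3) should release (1R,2R)-2-[(triisopropylsilyl)ethynyl]cyclobutane-1-carbaldehyde F8. Seyferth–Gilbert homologation with the Ohira–Bestmann reagent (K2CO3, MeOH, rt) should then give 17. Epimerisation next to the aldehyde would lead only to the less stable cis isomer, not to the enantiomer, since the other stereocentre is fixed.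

3. Step 8. What may go wrong: loss of the volatile diyne by evaporation, oxidative homocoupling to oligomers, slow oxidative addition of the electron-rich bromothiophene, or a stalled second coupling.

Fallback: it sets out from 17 and comes back at target 20 by a stepwise sequence in which the free diyne is never formed. Sonogashira coupling of 17 with one equivalent of 18 should give 5-{[(1R,2R)-2-[(triisopropylsilyl)ethynyl]cyclobutyl]ethynyl}-2,2'-bithiophene F9. Bu4NF in THF should then give the non-volatile terminal alkyne 5-{[(1R,2R)-2-ethynylcyclobutyl]ethynyl}-2,2'-bithiophene F10, and a second Sonogashira coupling with 18 should give 20.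

**Further compounds**

F1 | step 5 | cis-cyclobutane-1,2-dicarboxylic anhydride (3-oxabicyclo[3.2.0]heptane-2,4-dione, commercial) | O=C1OC(=O)[C@H]2CC[C@@H]12
F2 | step 5 | (1R,2S)-2-(methoxycarbonyl)cyclobutane-1-carboxylic acid | OC(=O)[C@@H]1CC[C@@H]1C(=O)OC
F3 | step 5 | (1R,2R)-2-(methoxycarbonyl)cyclobutane-1-carboxylic acid | OC(=O)[C@@H]1CC[C@H]1C(=O)OC
F4 | step 5 | [(1R,2R)-cyclobutane-1,2-diyl]dimethanol | OC[C@@H]1CC[C@H]1CO
F5 | step 5 | (1R,2R)-cyclobutane-1,2-dicarbaldehyde | O=C[C@@H]1CC[C@H]1C=O
F6 | step 5 | (1R,2R)-1,2-bis(2,2-dibromoethenyl)cyclobutane | BrC(Br)=C[C@@H]1CC[C@H]1C=C(Br)Br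
F7 | step 6 | 2-{chloro[(1R,2R)-2-[(triisopropylsilyl)ethynyl]cyclobutyl]methyl}-4,4,5,5-tetramethyl-1,3,2-dioxaborolane | CC(C)[Si](C(C)C)(C(C)C)C#C[C@@H]1CC[C@H]1C(Cl)B1OC(C)(C)C(C)(C)O1
F8 | step 6 | (1R,2R)-2-[(triisopropylsilyl)ethynyl]cyclobutane-1-carbaldehyde | CC(C)[Si](C(C)C)(C(C)C)C#C[C@@H]1CC[C@H]1C=O
F9 | step 8 | 5-{[(1R,2R)-2-[(triisopropylsilyl)ethynyl]cyclobutyl]ethynyl}-2,2'-bithiophene | CC(C)[Si](C(C)C)(C(C)C)C#C[C@@H]1CC[C@H]1C#Cc1ccc(-c2cccs2)s1
F10 | step 8 | 5-{[(1R,2R)-2-ethynylcyclobutyl]ethynyl}-2,2'-bithiophene | C#C[C@@H]1CC[C@H]1C#Cc1ccc(-c2cccs2)s1
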